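If dusk and summer stand side by side, they share the charges and the cold feed, and they part after 2.0 h: summer turns warm, while dusk stays cold for longer.

the same everywhere: starting material 0.20 M
- elm: activator 0.28 M (fed, over 2.0 h); temperature −5 °C; run made earlier
- alder: activator 0.44 M (fed, over 2.0 h); temperature 15 °C; run made earlier
- dusk: activator 0.200 M (fed, over 2.0 h); at 0 °C throughout; time 15 h
- summer: activator 0.200 M (fed, over 2.0 h); at 0 °C until 2.0 h, from then on at 30 °C; time 10 h

- elm (time / h: ring / %, starting material / %): 0.667: 0, 99.2; 1.00: 0, 99.0; 2.00: 0.1, 95.3; 3.00: 0.7, 90.0; 5.00: 1.2, 82.2; 8.00: 2.7, 72.0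
- alder (time / h: ring / %, starting material / %): 0.333: 0, 99.1; 0.500: 0.1, 97.1; 1.00: 0.9, 89.1; 1.33: 2.5, 81.5; 2.50: 15.6, 52.6; 4.00: 35.7, 30.1

(standard deviation of a reading: 0.5 percentage points)

* the flask that ends with the higher amount of ring, in percent of the starting material charged, or "neither" when 2 percentage points or less lies between them (dusk / summer / neither)
* final ring, as a percentage of the starting material charged, in dusk
* final ring, as a percentage of the starting material charged, in summer

- in percentages every species weighs as the starting material in it: one open dimer counts as two
- for ring the crystals are counted in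
- as a solid, counted per litre of solution: crystals
- steps thought possible: starting material + activator -> activated form; activated form -> ring; starting material + activated form -> open dimer; crystals <-> ring

The reckoning below is separate from the forecast and follows the fraction left.

1. After the feed, ln([activator]/[starting material]) climbs straight in time, with slope k times the excess of activator. Every loss of starting material is counted as activation. Elm's readings at 3.00 h and 8.00 h, with an excess of 0.0800 M, give k = 0.185 M⁻¹ h⁻¹. Alder's at 2.50 h and 4.00 h give 1.16 M⁻¹ h⁻¹.

2. These readings give 59.0 kJ mol⁻¹, so k is 0.301 M⁻¹ h⁻¹ at 0 °C and 3.93 M⁻¹ h⁻¹ at 30 °C.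

3. Activator enters in a straight line, so both flasks keep 94.2 % of their starting material at the end of the feed.

4. The charges are equal, so the two concentrations are taken as equal. The fraction left then falls as the end-of-feed fraction over one plus a dose. Summer's dose is 5.92 and dusk's is 0.736, a larger figure for summer. This number, k times [starting material] after the feed times the hours since, is the activation dose. Summer keeps 13.6 % and dusk 54.2 %.

5. This reckoning puts a ceiling on ring of 86.4 % in summer and 45.8 % in dusk. The readings of the earlier runs lie below the starting material lost: elm shows 2.7 % of ring for 28.0 % of starting material lost, and alder 35.7 % for 69.9 %, a larger share.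

The forecast names summer, with 15 % (11 % to 20 %) for dusk and 76 % (63 % to 85 %) for summer. For dusk it says “ring closure is slow”. Its activation constant at 30 °C is 3.4, which differs from the one reckoned here.

The flasks end with 16.7 % of ring in dusk and 76.6 % in summer, so summer holds more.

    starting material + activator → activated form (k = 8.20 × 10⁻⁵ M⁻¹ s⁻¹, Ea = 56.0 kJ mol⁻¹)
    activated form → ring (k = 1.80 × 10⁻⁵ s⁻¹, Ea = 88.0 kJ mol⁻¹)
    starting material + activated form → open dimer (k = 3.00 × 10⁻⁵ M⁻¹ s⁻¹, Ea = 67.0 kJ mol⁻¹)
    crystals ⇌ ring, rate k4*(cs4 - [ring]) while solid is left; crystals form when [ring] > cs4 (solubility = 0.150 M, k = 0.00210 s⁻¹)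
    (constants at 0 °C)

Summer's dose of 5.92 stands beside 12.8 % of starting material at its end, where the reckoning said 13.6 %. Kept cold until 150 h, dusk reaches a dose of 8.38, larger than summer's; the reckoned fraction left is 10.0 %, and the simulated amount is 6.00 %. The time allowed is the main reason for dusk's low ring: dusk holds 16.7 % of ring at 15 h and 75.1 % at 150 h.

All runs are simulated with made-up constants, noise included.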